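At 40 h the reading comes long after Friday's flask stopped moving: its product stood level from 6.00 h to 25.0 h. The thing to watch is therefore the height of that level, and the useful number is what fails to reach it.

| flask | substrate | reagent | free catalyst | remark | time |
|---|---|---|---|---|---|
| Friday's | 0.25 M | 0.25 M | 0.50 mM | the very flask that is asked about, followed so far |  |
| Tuesday's | 0.25 M | 0.38 M | 0.50 mM | run made earlier |  |
| flask | 0.25 M | 0.250 M | 0.50 mM |  | 40 h |

- Friday's (time / h: product / %): 2.00: 30.9; 6.00: 51.0; 12.0: 51.0; 15.0: 50.1; 25.0: 49.9
- Tuesday's (time / h: product / %): 1.50: 25.4; 3.00: 50.5; 5.00: 53.1; 6.00: 52.9; 8.00: 53.2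

(readings scatter by 0.5 percentage points)

- percentages count the substrate that a species holds: one homo dimer counts as two
- product taken out counts as made
- the earlier runs were read with a standard deviation of 0.5 percentage points
- reactions considered so far: substrate + catalyst intermediate B -> catalyst intermediate C; 2 substrate -> homo dimer; catalyst intermediate C -> free catalyst + product; reagent + free catalyst <-> catalyst intermediate A; 2 catalyst intermediate A <-> resting dimer; catalyst intermediate A -> catalyst intermediate B
- additions bring no volume worth counting

- elm: at 40 h add free catalyst, 100 % of the amount charged, then wait 40 h
- cedar: at 40 h add reagent, 100 % of the amount charged, then wait 40 h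
- alder: change nothing and wait 40 h more
- larch: at 40 h take out 90 % of the product then present, then wait 40 h

* product, in percent of the substrate first charged, at 40 h
* the option that brings most further product ("none" if no option brings more than 2 percentage points) (elm / cedar / alder / larch / none)
* product present, with what was taken out counted in, in percent of the substrate first charged, after elm
* product present, with what was taken out counted in, in percent of the substrate first charged, after alder

The mean of Friday's level gives the part missing:

mean of Friday's level = 50.5 %

one minus that mean = 49.5 %

This is the lost share: the part of the substrate charged that does not reach product. Tuesday's flask, with more reagent, looks nearly the same, and its last 3 readings give: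

Tuesday's lost share = 46.9 %

Reckoned at one reagent per product, Friday's flask keeps 49.5 % of its reagent at the level. Among the reactions considered, the other way out for substrate is homo dimer, which goes with [substrate] squared. Tuesday's flask reads 25.4 % at 1.50 h and Friday's 30.9 % at 2.00 h, so Tuesday's flask makes product faster. Tuesday's flask also loses less, by 2.6 percentage points.

The reckoning here carries Friday's lost share forward unchanged, so product at 40 h is 50.5 %. The forecast gives 50.5 % at 40 h, 50.5 % after elm, 50.5 % after alder, and none as the best option: “No option can make more product, because none returns substrate.”

The flask gives 50.3 % at 40 h, 50.3 % after elm, 50.3 % after alder, and none as the best option.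

    substrate + catalyst intermediate B → catalyst intermediate C (k = 1500 M⁻¹ min⁻¹)
    2 substrate → homo dimer (k = 0.0270 M⁻¹ min⁻¹)
    catalyst intermediate C → free catalyst + product (k = 25.0 min⁻¹)
    reagent + free catalyst ⇌ catalyst intermediate A (K = 1.90 M⁻¹, k = 350 M⁻¹ min⁻¹)
    2 catalyst intermediate A ⇌ resting dimer, settled at all times (K = 19000 M⁻¹)
    catalyst intermediate A → catalyst intermediate B (k = 8.60 min⁻¹)

At 40.0 h, substrate, the limiting reagent, stands at 0 % in Friday's flask, and the lost share, read as 49.5 % from the level, stands in that flask as 49.7 % of homo dimer. Homo dimer formation is the main reason for the level: the same run without that step reaches >99.9 % against 50.3 %. The neighbour charged with 3.0 × 10⁻⁴ M of free catalyst reaches 44.1 % of product, so its lost share grows to 55.9 %, and its homo dimer stands at 55.9 %.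

(The data stem from a simulated flask with constants of no real substance.)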